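## The problem

Target 17, (2S)-5-hydroxy-2-(4-hydroxyphenyl)-7-methoxy-6,8-bis(3-methylbut-2-enyl)chroman-4-one, is a flavanone. The fully substituted benzene ring A is fused along C4a–C8a to the dihydropyranone ring C, and ring B, a para-hydroxyphenyl group, is joined to C2 by the single bond C2–C1'. Ring A carries six different substituents in a fixed order (C5 hydroxyl, C6 prenyl, C7 methoxyl, C8 prenyl, O1, the C4a acyl carbon), so three phloroglucinol oxygens must be told apart and two prenyl groups must go onto carbon, not oxygen. C2 is the only stereocenter, and nothing else in the molecule can relay control to it, so a chiral catalyst has to set it. It is also fragile: it is β to the C4 ketone and bonded to the phenolic O1, so base can open ring C by retro-oxa-Michael reaction, and a free 4'-phenoxide adds a quinone-methide route to the same ring opening. The two prenyl groups are trisubstituted alkenes ortho to oxygen: strong acid cyclizes them onto a neighbouring phenol, quinone oxidants turn an ortho-prenylphenol into a chromene, and hydrogenation or hydrogenolysis is excluded. The C5 hydroxyl is hydrogen-bonded to the C4 carbonyl, which makes it the least reactive phenol and its acetal ethers the easiest to cleave with acid. The enabling feature is ring B itself: C1' and C2' can be read as a terminal alkyne on C2, and C3'–C6' with the oxygen on C4' as a 2-silyloxybuta-1,3-diene, so the arene can be grown on a C2 ethynyl group after the stereocenter exists.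

## Retrosynthesis

**17 from 16.** The last cuts are the O–Si bond at C4' and the O–CH2 bond at C5, leading back to the aryl trimethylsilyl ether 16 with a methoxymethyl (MOM) group on the C5 oxygen. Both come off with dilute acid. Base is avoided at the end because it would threaten C2. The C5 oxygen must be masked during the oxidation that precedes this step, since a free phenol next to a prenyl group would be oxidized to a chromene. An acetal is preferred to an ester (basic removal) or a benzyl ether (hydrogenolysis). The forward step has to be mild enough that the freed C5 hydroxyl does not add to the C6 prenyl group.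

**16 from 15.** Ring B of 16 is taken back to the cyclohexa-1,4-diene 15 by adding two hydrogens at C3' and C6'. No skeletal bond changes. The precursor is the direct product of a diene and alkyne union, and its two doubly allylic methylenes are far better hydride donors than anything else in the molecule. The forward step needs an oxidant that stops at one equivalent.

**15 from 13 and 14 (key disconnection).** Cutting C1'–C6' and C2'–C3' splits 15 into the (S)-2-ethynylchromanone 13 and commercial 2-(trimethylsilyloxy)buta-1,3-diene 14. The neighbouring cuts are C2–C1' (an aryl nucleophile added to chromone 8) and O1–C2 (oxa-Michael closure of a chalcone).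

- The chalcone closure has no reliable enantioselective version for an unactivated substrate.
- The aryl addition is the shortest alternative and is kept as the reserve for the key step. It would ask a neutral, doubly donor-stabilized vinylogous ester with a peri substituent to accept an electron-rich arylmetal that is prone to protodemetalation.
- The alkyne and diene union forms ring B at a sterically open alkyne remote from ring A. It brings the C4' oxygen with the diene and uses a neutral catalyst that has no reason to touch C2.

The precursor 13 has lost six carbons and one ring. The forward reaction must give the para and not the meta regioisomer and must ignore the prenyl alkenes and the ketone.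

**13 from 12, and 12 from 8 and 9.** The terminal alkyne comes from its C-silyl derivative 12. The C2–C(sp) bond is then cut to give the flat, achiral chromone 8 and trimethylsilylacetylene 9. In the forward sense 8 is O-silylated to the 4-silyloxybenzopyrylium ion 10, which a chiral copper acetylide attacks at C2 to give enol ether 11, hydrolysed to 12. The donor groups on ring A, a handicap for conjugate addition to 8 itself, stabilize the pyrylium ion. This cut is preferred to an aldol and Mitsunobu sequence, which would need a separate asymmetric step and more operations. The forward reactions must give face selectivity at C2 and a C-desilylation that is not basic.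

**8 from 5 and 6.** Cutting O1–C2 and C2–C3 returns the 2-hydroxyacetophenone 5 and the one-carbon reagent N,N-dimethylformamide dimethyl acetal 6, via enaminone 7. A formate Claisen condensation would need strong acid for the final dehydration. The enaminone closes under weak acid, which the MOM ether and the prenyl groups tolerate.

**5 from 4, 4 from 3, 3 from 1 and 2.** The MOM group, the C7 methyl group and both prenyl groups are removed in turn, giving commercial 2,4,6-trihydroxyacetophenone 1 and 1-bromo-3-methylbut-2-ene 2. The order follows the intrinsic reactivity of the ring.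

- The triphenol 1 is the best carbon nucleophile and has only two free ring positions.
- The hydroxyl para to the acetyl group of 3 is the most acidic and is methylated first.
- The two remaining hydroxyls of 4 are equivalent by symmetry, and after one is protected the other is locked in a hydrogen bond.

Because 3 and 4 are symmetric, no regiochemical choice arises when ring C is closed.

## Roads not taken

**Alternative 1:** The cut is at the two ring-carbon to CH2 bonds of the prenyl groups. In the forward step the bis(1,1-dimethylallyl) ether A2 of 2,6-dihydroxy-4-methoxyacetophenone is heated. Two [3,3] shifts with allylic inversion deliver linear prenyl groups to the ring carbons next to each oxygen and free both phenols, giving A1.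

- Merits: delivery is intramolecular, so there is no O-alkylation, no geminal dialkylation and exactly one prenyl group per position. In regiocontrol this is better than the direct prenylation of step 1.
- Weak points: A2 needs tertiary allyl ethers on two phenols that flank a carbonyl, one of them hydrogen-bonded. That normally takes propargylation and semi-hydrogenation, so three or four operations replace two. Tertiary allyl aryl ethers can also lose isoprene on heating. The strategy also leaves ring B and C2 unsolved.
- Comparison: A1 is the same compound as 4, so this road joins the chosen one and competes only with steps 1 and 2. The chosen plan sets brevity against its better selectivity and keeps the Claisen sequence as the reserve for step 1.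

**Alternative 2:** The cut is at C5–C6 and C7–C8 of ring A. In the forward step the 3-silyloxy-2-prenylcyclobutenone A4 is heated with the prenyl methoxyalkyne A5. A vinylketene forms, adds to the alkyne, and the resulting cyclobutenone opens and closes again by 4π and 6π electrocyclic steps to the phenol A3.

- Merits: every ring A substituent is placed by connectivity, and the three oxygens emerge already differentiated (free hydroxyl, methyl ether, silyl ether). This is better than the chosen plan, which relies on selectivity between similar phenols and on a statistical C-prenylation.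
- Weak points: A4 and A5 are sensitive compounds that each need several steps. The ketene intermediates carry tethered trisubstituted alkenes that can intercept them. The only free position of A3 lies between two oxygen substituents and must still be acylated. Ring C, ring B and C2 all remain to be made.
- Comparison: it replaces three short steps from a commercial arene by a much longer sequence and does not touch the stereochemical problem. The chosen plan accepts a less selective first step in exchange.

**Alternative 3:** The cut is at C4a–C5 and C8–C8a. In the forward step the 1,3-dimethoxy-1-silyloxy diene A8, bearing both prenyl groups, adds across the C4a=C8a bond of the enantiopure sulfinyl dihydropyranone A7. Loss of benzenesulfenic acid, methanol and silanol aromatizes ring A and gives A6.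

- Merits: it is the most convergent plan. C2 and ring B arrive together in A7, which an asymmetric hetero-Diels–Alder reaction can supply. Polar matching fixes the regiochemistry, the C5 hydroxyl appears free, and A6 is one deprotection from 17. If the cycloaddition worked, this road would be shorter in its longest linear sequence than the chosen one.
- Weak points: both bond-forming termini of A8 are substituted, and the dienophile is a vinylogous ester that the sulfinyl group activates only modestly. The forcing conditions this implies endanger the ketene acetal and invite retro-oxa-Michael opening of A7 at C2. Making A8 with defined enol ether regiochemistry from a doubly prenylated β-keto ester takes several steps.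
- Comparison: the chosen plan sets against its convergence that each bond-forming step belongs to a reaction class known on closely related substrates, and that ring B is formed at an unhindered alkyne and not at a congested ring fusion.

Key step: step 7

Assumption: in step 5 the bis(oxazoline) ligand L* is the antipode of 2,2'-(propane-2,2-diyl)bis(4-phenyl-4,5-dihydrooxazole) that delivers the 2S product. The sense of induction is taken to follow that of unsubstituted chromone, and the configuration of 12 is to be confirmed before material is carried on.

## Route

Step 1
Reactants: 1 1-(2,4,6-trihydroxyphenyl)ethanone; 2 1-bromo-3-methylbut-2-ene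
Product: 3 1-[2,4,6-trihydroxy-3,5-bis(3-methylbut-2-enyl)phenyl]ethanone
Conditions: 2 (2.1 equiv), 10% aq. KOH, 0 °C to rt
Reagents that add atoms: none
Why: C-alkylation of an ambident acylphloroglucinolate; in water the oxygens are solvated and the soft allylic bromide attacks the two free ring carbons, as in the known prenylation of acylphloroglucinols. The bromide is limited to two equivalents to hold back geminal dialkylation.

Step 2
Reactants: 3 1-[2,4,6-trihydroxy-3,5-bis(3-methylbut-2-enyl)phenyl]ethanone
Product: 4 1-[2,6-dihydroxy-4-methoxy-3,5-bis(3-methylbut-2-enyl)phenyl]ethanone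
Conditions: Me2SO4 (1.05 equiv), K2CO3 (1.0 equiv), acetone, rt
Reagents that add atoms: dimethyl sulfate, COS(=O)(=O)OC
Why: Williamson ether synthesis; the hydroxyl para to the acetyl group is the most acidic, so one equivalent of weak base forms its phenoxide selectively. The hard sulfate electrophile favours O- over C-methylation.

Step 3
Reactants: 4 1-[2,6-dihydroxy-4-methoxy-3,5-bis(3-methylbut-2-enyl)phenyl]ethanone
Product: 5 1-[2-hydroxy-4-methoxy-6-(methoxymethoxy)-3,5-bis(3-methylbut-2-enyl)phenyl]ethanone
Conditions: MOMCl (1.2 equiv), i-Pr2NEt (1.5 equiv), CH2Cl2, 0 °C
Reagents that add atoms: chloromethyl methyl ether, COCCl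
Why: O-alkylation with an α-chloro ether; the two hydroxyls of 4 are equivalent, and after the first is protected the second is held in a hydrogen bond to the ketone and resists the amine-base conditions. This is the known chelation-controlled mono-protection of 2,6-dihydroxyaryl ketones.

Step 4
Reactants: 5 1-[2-hydroxy-4-methoxy-6-(methoxymethoxy)-3,5-bis(3-methylbut-2-enyl)phenyl]ethanone; 6 N,N-dimethylformamide dimethyl acetal
Product: 8 7-methoxy-5-(methoxymethoxy)-6,8-bis(3-methylbut-2-enyl)chromen-4-one, via enaminone 7 (not isolated)
Conditions: 6 (3 equiv), toluene, 90 °C; then AcOH, toluene, 40 °C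
Reagents that add atoms: none
Why: Condensation of the methyl ketone with the formamide acetal gives the enaminone; the phenol then adds to its β-carbon and dimethylamine leaves (addition and elimination), the standard enaminone route to 2,3-unsubstituted chromones. Acetic acid protonates the vinylogous amide but should be too weak to cleave the MOM ether or cyclize a prenyl group.

Step 5
Reactants: 8 7-methoxy-5-(methoxymethoxy)-6,8-bis(3-methylbut-2-enyl)chromen-4-one; 9 ethynyltrimethylsilane
Product: 12 (2S)-7-methoxy-5-(methoxymethoxy)-6,8-bis(3-methylbut-2-enyl)-2-[(trimethylsilyl)ethynyl]chroman-4-one, via benzopyrylium triflate 10 (not isolated), via silyl enol ether 11 (not isolated)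
Conditions: t-BuMe2SiOTf (1.2 equiv), 2,6-di-tert-butylpyridine (0.2 equiv), CH2Cl2, 0 °C; then CuI (10 mol %), L* (12 mol %), 9 (1.5 equiv), i-Pr2NEt (1.5 equiv), −40 °C; then 1 M aq. HCl, THF, 0 °C
Reagents that add atoms: none
Why: Copper-catalysed enantioselective alkynylation of a chromone-derived 4-silyloxybenzopyrylium ion, a known reaction of 2-unsubstituted chromones; the C5 and C7 oxygen donors stabilize the cation. The copper acetylide bound to the chiral bis(oxazoline) attacks one enantiotopic face of the planar ion at C2, so C2 is set by catalyst control, and cold dilute acid hydrolyses the enol ether to the ketone. The hindered pyridine scavenges adventitious triflic acid to protect the prenyl groups.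

Step 6
Reactants: 12 (2S)-7-methoxy-5-(methoxymethoxy)-6,8-bis(3-methylbut-2-enyl)-2-[(trimethylsilyl)ethynyl]chroman-4-one
Product: 13 (2S)-2-ethynyl-7-methoxy-5-(methoxymethoxy)-6,8-bis(3-methylbut-2-enyl)chroman-4-one
Conditions: AgNO3 (10 mol %), acetone/H2O, rt
Reagents that add atoms: none
Why: Silver-catalysed protodesilylation of an alkynylsilane, which runs at neutral pH. Carbonate or unbuffered fluoride is avoided because base could open the β-aryloxy ketone by retro-oxa-Michael reaction and erode C2.

Step 7
Reactants: 13 (2S)-2-ethynyl-7-methoxy-5-(methoxymethoxy)-6,8-bis(3-methylbut-2-enyl)chroman-4-one; 14 2-(trimethylsilyloxy)buta-1,3-diene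
Product: 15 (2S)-7-methoxy-5-(methoxymethoxy)-6,8-bis(3-methylbut-2-enyl)-2-[4-(trimethylsilyloxy)cyclohexa-1,4-dien-1-yl]chroman-4-one
Conditions: CoBr2(dppe) (10 mol %), Zn powder (20 mol %), ZnI2 (20 mol %), 14 (2 equiv), CH2Cl2, rt
Reagents that add atoms: none
Why: Zinc reduces the divalent cobalt complex to a monovalent cobalt bisphosphine species and ZnI2 abstracts halide to open coordination sites; the diene and the terminal alkyne bind, couple oxidatively to a cobaltacycle, and reductive elimination releases the cyclohexa-1,4-diene, so C1'–C6' and C2'–C3' form in one catalytic cycle. The closest known reaction type is the cobalt-catalysed neutral Diels–Alder reaction of unactivated terminal alkynes with 2-substituted buta-1,3-dienes, 2-silyloxydienes included. Ring B closes as a six-membered carbocycle in a formal [4+2] mode, the second C–C bond being made by reductive elimination at cobalt and not by a concerted pericyclic step. No stereocenter is created; C2 is a propargylic spectator whose bonds are untouched, and the neutral, base-free medium offers the β-aryloxy ketone no path to ring opening. The step needs regioselectivity and chemoselectivity: the dppe ligand places the diene substituent away from the alkyne substituent in the metallacycle, which puts the silyloxy group on C4' (para) and not on C3', and the sterically open terminal alkyne is engaged in preference to the trisubstituted prenyl alkenes and the aryl ketone. The diene is used in excess and 15 is filtered dry and carried on crude, because its silyl enol ether is the one fragile function formed.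

Step 8
Reactants: 15 (2S)-7-methoxy-5-(methoxymethoxy)-6,8-bis(3-methylbut-2-enyl)-2-[4-(trimethylsilyloxy)cyclohexa-1,4-dien-1-yl]chroman-4-one
Product: 16 (2S)-7-methoxy-5-(methoxymethoxy)-6,8-bis(3-methylbut-2-enyl)-2-[4-(trimethylsilyloxy)phenyl]chroman-4-one
Conditions: DDQ (1.05 equiv), toluene, 0 °C to rt
Reagents that add atoms: none
Why: Dehydrogenation of a cyclohexa-1,4-diene by hydride abstraction and proton loss; the gain of aromaticity should make the doubly allylic ring B methylenes react well before the prenyl methylenes or C2–H at one equivalent of oxidant. No free phenol is present, so oxidative chromene formation from the prenyl groups has no entry point.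

Step 9
Reactants: 16 (2S)-7-methoxy-5-(methoxymethoxy)-6,8-bis(3-methylbut-2-enyl)-2-[4-(trimethylsilyloxy)phenyl]chroman-4-one
Product: 17 (2S)-5-hydroxy-2-(4-hydroxyphenyl)-7-methoxy-6,8-bis(3-methylbut-2-enyl)chroman-4-one
Conditions: 3 M aq. HCl/MeOH (1:5), rt
Reagents that add atoms: none
Why: Acid-catalysed methanolysis of the aryl silyl ether and of the MOM acetal, the latter assisted by the peri carbonyl; dilute acid at room temperature is the usual way to unmask prenylated flavanones without cyclizing the prenyl groups. Acid is chosen over base so that the 4'-hydroxyflavanone is not opened at C2.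

## Compound list

1 | 1-(2,4,6-trihydroxyphenyl)ethanone | CC(=O)c1c(O)cc(O)cc1O | starting material
2 | 1-bromo-3-methylbut-2-ene | CC(C)=CCBr | starting material
3 | 1-[2,4,6-trihydroxy-3,5-bis(3-methylbut-2-enyl)phenyl]ethanone | CC(=O)c1c(O)c(CC=C(C)C)c(O)c(CC=C(C)C)c1O | intermediate
4 | 1-[2,6-dihydroxy-4-methoxy-3,5-bis(3-methylbut-2-enyl)phenyl]ethanone | CC(=O)c1c(O)c(CC=C(C)C)c(OC)c(CC=C(C)C)c1O | intermediate
5 | 1-[2-hydroxy-4-methoxy-6-(methoxymethoxy)-3,5-bis(3-methylbut-2-enyl)phenyl]ethanone | CC(=O)c1c(O)c(CC=C(C)C)c(OC)c(CC=C(C)C)c1OCOC | intermediate
6 | N,N-dimethylformamide dimethyl acetal | COC(OC)N(C)C | starting material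
7 | (E)-3-(dimethylamino)-1-[2-hydroxy-4-methoxy-6-(methoxymethoxy)-3,5-bis(3-methylbut-2-enyl)phenyl]prop-2-en-1-one | CN(C)/C=C/C(=O)c1c(O)c(CC=C(C)C)c(OC)c(CC=C(C)C)c1OCOC | intermediate
8 | 7-methoxy-5-(methoxymethoxy)-6,8-bis(3-methylbut-2-enyl)chromen-4-one | COc1c(CC=C(C)C)c(OCOC)c2c(c1CC=C(C)C)OC=CC2=O | intermediate
9 | ethynyltrimethylsilane | C#C[Si](C)(C)C | starting material
10 | 4-(tert-butyldimethylsilyloxy)-7-methoxy-5-(methoxymethoxy)-6,8-bis(3-methylbut-2-enyl)chromenylium trifluoromethanesulfonate | COc1c(CC=C(C)C)c(OCOC)c2c(O[Si](C)(C)C(C)(C)C)cc[o+]c2c1CC=C(C)C.[O-]S(=O)(=O)C(F)(F)F | intermediate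
11 | (2S)-4-(tert-butyldimethylsilyloxy)-7-methoxy-5-(methoxymethoxy)-6,8-bis(3-methylbut-2-enyl)-2-[(trimethylsilyl)ethynyl]-2H-chromene | COc1c(CC=C(C)C)c(OCOC)c2c(c1CC=C(C)C)O[C@H](C#C[Si](C)(C)C)C=C2O[Si](C)(C)C(C)(C)C | intermediate
12 | (2S)-7-methoxy-5-(methoxymethoxy)-6,8-bis(3-methylbut-2-enyl)-2-[(trimethylsilyl)ethynyl]chroman-4-one | COc1c(CC=C(C)C)c(OCOC)c2c(c1CC=C(C)C)O[C@H](C#C[Si](C)(C)C)CC2=O | intermediate
13 | (2S)-2-ethynyl-7-methoxy-5-(methoxymethoxy)-6,8-bis(3-methylbut-2-enyl)chroman-4-one | COc1c(CC=C(C)C)c(OCOC)c2c(c1CC=C(C)C)O[C@H](C#C)CC2=O | intermediate
14 | 2-(trimethylsilyloxy)buta-1,3-diene | C=CC(=C)O[Si](C)(C)C | starting material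
15 | (2S)-7-methoxy-5-(methoxymethoxy)-6,8-bis(3-methylbut-2-enyl)-2-[4-(trimethylsilyloxy)cyclohexa-1,4-dien-1-yl]chroman-4-one | COc1c(CC=C(C)C)c(OCOC)c2c(c1CC=C(C)C)O[C@H](C1=CCC(O[Si](C)(C)C)=CC1)CC2=O | intermediate
16 | (2S)-7-methoxy-5-(methoxymethoxy)-6,8-bis(3-methylbut-2-enyl)-2-[4-(trimethylsilyloxy)phenyl]chroman-4-one | COc1c(CC=C(C)C)c(OCOC)c2c(c1CC=C(C)C)O[C@H](c1ccc(O[Si](C)(C)C)cc1)CC2=O | intermediate
17 | (2S)-5-hydroxy-2-(4-hydroxyphenyl)-7-methoxy-6,8-bis(3-methylbut-2-enyl)chroman-4-one | COc1c(CC=C(C)C)c(O)c2c(c1CC=C(C)C)O[C@H](c1ccc(O)cc1)CC2=O | target

## Step count and least certain steps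

Total steps: 9. Longest linear sequence: 9 steps, from 1 to 17.

**Step 7 (key step).** The most likely failure is that cobalt consumes the alkyne by cyclotrimerization, or the diene by dimerization, faster than the crossed coupling, because the chelating array of O1, the C4 ketone and the MOM oxygens can slow turnover. A second risk is premature hydrolysis of the silyl enol ether to a β,γ-enone that a mild hydride acceptor cannot aromatize. The fallback leaves the alkyne route and sets out from chromone 8. Asymmetric 1,4-addition of 4-(methoxymethoxy)phenylboronic acid, catalysed by monovalent rhodium from [Rh(OH)(cod)]2 and an electron-poor atropisomeric bisphosphine (the antipode that gives 2S) in aqueous toluene, should give (2S)-7-methoxy-5-(methoxymethoxy)-2-[4-(methoxymethoxy)phenyl]-6,8-bis(3-methylbut-2-enyl)chroman-4-one F1. The acid conditions of step 9 then remove both acetals, and the route is rejoined at 17.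

**Step 5.** The most likely failure is erosion of enantioselectivity: the hindered, electron-rich pyrylium ion reacts slowly and a ligand-free background addition can compete. Partial cleavage of the MOM ether by the silyl triflate is the second risk. The fallback replaces asymmetric catalysis by resolution. From 8, the same pyrylium formation followed by CuI and i-Pr2NEt without a chiral ligand should give racemic 7-methoxy-5-(methoxymethoxy)-6,8-bis(3-methylbut-2-enyl)-2-[(trimethylsilyl)ethynyl]chroman-4-one F2. Preparative chromatography on a chiral stationary phase separates the enantiomers, and the 2S enantiomer is 12, where the route is rejoined.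

**Step 1.** The most likely failure is poor control of the degree and site of alkylation: monoprenylation, O-prenylation and geminal dialkylation with loss of aromaticity would give a mixture that is hard to separate. The fallback installs the prenyl groups by sigmatropic shift.

- From 1, methylation as in step 2 gives 1-(2,6-dihydroxy-4-methoxyphenyl)ethanone F3.
- Double O-alkylation with 3-chloro-3-methylbut-1-yne (CuCl2·2H2O cat., DBU, MeCN, 0 °C) gives 1-[4-methoxy-2,6-bis(2-methylbut-3-yn-2-yloxy)phenyl]ethanone F4.
- Semi-hydrogenation over Pd/CaCO3 poisoned with Pb(OAc)2 and quinoline gives 1-[4-methoxy-2,6-bis(2-methylbut-3-en-2-yloxy)phenyl]ethanone F5, the same compound as A2.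
- Heating in xylene at 130 °C effects the double aromatic Claisen rearrangement and rejoins the route at 4.

**Step 8.** The most likely failure is over-oxidation: hydride abstraction at the benzylic and allylic prenyl methylenes or dehydrogenation across C2–C3, made worse if the enol ether hydrolyses before it is oxidized. The fallback changes the mechanism to a Saegusa–Ito oxidation, which acts only at the silyl enol ether. From 15, stoichiometric Pd(OAc)2 in MeCN at room temperature forms a divalent palladium enolate. β-Hydride elimination gives a cyclohexa-2,4-dienone that tautomerizes to (2S)-2-(4-hydroxyphenyl)-7-methoxy-5-(methoxymethoxy)-6,8-bis(3-methylbut-2-enyl)chroman-4-one F6. The conditions of step 9 then give 17.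

**Step 4.** The most likely failure is partial loss of the MOM group during the acid-promoted ring closure, or incomplete closure under the weak acid. The fallback takes the acid-labile group out of the acidic step by reversing the order. From 4, the formamide acetal 6 gives (E)-1-[2,6-dihydroxy-4-methoxy-3,5-bis(3-methylbut-2-enyl)phenyl]-3-(dimethylamino)prop-2-en-1-one F7. This is closed with conc. HCl in CH2Cl2 at room temperature to 5-hydroxy-7-methoxy-6,8-bis(3-methylbut-2-enyl)chromen-4-one F8. Treatment with NaH and MOMCl in DMF then rejoins the route at 8.

## Further compounds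

F1 | step 7 | (2S)-7-methoxy-5-(methoxymethoxy)-2-[4-(methoxymethoxy)phenyl]-6,8-bis(3-methylbut-2-enyl)chroman-4-one | COc1c(CC=C(C)C)c(OCOC)c2c(c1CC=C(C)C)O[C@H](c1ccc(OCOC)cc1)CC2=O
F2 | step 5 | racemic 7-methoxy-5-(methoxymethoxy)-6,8-bis(3-methylbut-2-enyl)-2-[(trimethylsilyl)ethynyl]chroman-4-one | COc1c(CC=C(C)C)c(OCOC)c2c(c1CC=C(C)C)OC(C#C[Si](C)(C)C)CC2=O
F3 | step 1 | 1-(2,6-dihydroxy-4-methoxyphenyl)ethanone | CC(=O)c1c(O)cc(OC)cc1O
F4 | step 1 | 1-[4-methoxy-2,6-bis(2-methylbut-3-yn-2-yloxy)phenyl]ethanone | CC(=O)c1c(OC(C)(C)C#C)cc(OC)cc1OC(C)(C)C#C
F5 | step 1 | 1-[4-methoxy-2,6-bis(2-methylbut-3-en-2-yloxy)phenyl]ethanone | CC(=O)c1c(OC(C)(C)C=C)cc(OC)cc1OC(C)(C)C=C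
F6 | step 8 | (2S)-2-(4-hydroxyphenyl)-7-methoxy-5-(methoxymethoxy)-6,8-bis(3-methylbut-2-enyl)chroman-4-one | COc1c(CC=C(C)C)c(OCOC)c2c(c1CC=C(C)C)O[C@H](c1ccc(O)cc1)CC2=O
F7 | step 4 | (E)-1-[2,6-dihydroxy-4-methoxy-3,5-bis(3-methylbut-2-enyl)phenyl]-3-(dimethylamino)prop-2-en-1-one | CN(C)/C=C/C(=O)c1c(O)c(CC=C(C)C)c(OC)c(CC=C(C)C)c1O
F8 | step 4 | 5-hydroxy-7-methoxy-6,8-bis(3-methylbut-2-enyl)chromen-4-one | COc1c(CC=C(C)C)c(O)c2c(c1CC=C(C)C)OC=CC2=O
A1 | alternative 1 | 1-[2,6-dihydroxy-4-methoxy-3,5-bis(3-methylbut-2-enyl)phenyl]ethanone | CC(=O)c1c(O)c(CC=C(C)C)c(OC)c(CC=C(C)C)c1O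
A2 | alternative 1 | 1-[4-methoxy-2,6-bis(2-methylbut-3-en-2-yloxy)phenyl]ethanone | CC(=O)c1c(OC(C)(C)C=C)cc(OC)cc1OC(C)(C)C=C
A3 | alternative 2 | 3-methoxy-2,4-bis(3-methylbut-2-enyl)-5-(triisopropylsilyloxy)phenol | COc1c(CC=C(C)C)c(O)cc(O[Si](C(C)C)(C(C)C)C(C)C)c1CC=C(C)C
A4 | alternative 2 | 2-(3-methylbut-2-enyl)-3-(triisopropylsilyloxy)cyclobut-2-en-1-one | O=C1CC(O[Si](C(C)C)(C(C)C)C(C)C)=C1CC=C(C)C
A5 | alternative 2 | 1-methoxy-5-methylhex-4-en-1-yne | COC#CCC=C(C)C
A6 | alternative 3 | (2S)-5-hydroxy-7-methoxy-2-[4-(methoxymethoxy)phenyl]-6,8-bis(3-methylbut-2-enyl)chroman-4-one | COc1c(CC=C(C)C)c(O)c2c(c1CC=C(C)C)O[C@H](c1ccc(OCOC)cc1)CC2=O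
A7 | alternative 3 | (2S)-2-[4-(methoxymethoxy)phenyl]-5-(phenylsulfinyl)-2,3-dihydropyran-4-one | O=C1C[C@@H](c2ccc(OCOC)cc2)OC=C1S(=O)c1ccccc1
A8 | alternative 3 | 1,3-dimethoxy-7-methyl-2-(3-methylbut-2-enyl)-1-(trimethylsilyloxy)octa-1,3,6-triene | COC(O[Si](C)(C)C)=C(CC=C(C)C)C(OC)=CCC=C(C)C
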